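**Retrosynthetic overview**
- The two sulfate esters go on last, onto the phenols at C5 of ring A and C4 of ring B, which are freed by hydrogenolysis of benzyl ethers; the oxygens that stay free in the target (on C3 of ring A and on C2 and C6 of ring B) are held as acetates through sulfation.
- The strategy rests on ring B: a benzene with oxygen on its C1 (the ether oxygen to ring A), C2, C4 and C6. It is the folded form of a 6-aryloxy-3,5-dioxohexanoate, with chain C1 to C6 becoming ring B C2, C3, C4, C5, C6 and C1.
- Ring B is therefore cut between its C1 and C2 and traced back to a 4-(benzyloxy)-6-(aryloxymethyl)-2-pyranone, which keeps the oxygen on C4 of ring B apart from those on C2 and C6 as a benzyl enol ether.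
- The pyranone comes from the methyl acetoacetate dianion and an aryloxyacetate, so the hindered diaryl ether at C1 of ring B begins as a simple Williamson alkyl ether made with methyl bromoacetate.
- Ring order: ring A is bought as phloroglucinol and desymmetrized (benzyl on the C5 oxygen, methoxymethyl on the C3 oxygen, the C1 oxygen becoming the bridge); the pyranone is a temporary ring; ring B is closed in step 7.

Key step: step 7

Assumption: the target is taken as the free bis(hydrogen sulfate) as drawn. Aryl hydrogen sulfates lose SO3 slowly in acid, so the last proton exchange is done cold and the product is lyophilized at once.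

**Route**

Step 1
Reactants: 1 phloroglucinol; 2 benzyl bromide
Product: 3 5-(benzyloxy)benzene-1,3-diol
Conditions: 1 (3 equiv), BnBr (1 equiv), K2CO3 (1.1 equiv), DMF, 0 °C to rt; excess 1 removed by water wash
Reagents that add atoms: benzyl bromide, BrCc1ccccc1
Why: Williamson etherification with the triphenol in excess should give the monobenzyl ether as the main alkylated product, the polar aprotic medium favoring O- over C-benzylation.

Step 2
Reactants: 3 5-(benzyloxy)benzene-1,3-diol; 4 chloromethyl methyl ether
Product: 5 3-(benzyloxy)-5-(methoxymethoxy)phenol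
Conditions: MOMCl (1.0 equiv), K2CO3, acetone, 0 °C to rt; recovered 3 recycled
Reagents that add atoms: chloromethyl methyl ether, COCCl
Why: Williamson-type O-alkylation of the symmetric diol with one equivalent of MOMCl is statistical, so the monoether should form beside recoverable 3 and a separable bis-ether.

Step 3
Reactants: 5 3-(benzyloxy)-5-(methoxymethoxy)phenol; 6 methyl bromoacetate
Product: 7 methyl 2-[3-(benzyloxy)-5-(methoxymethoxy)phenoxy]acetate
Conditions: methyl bromoacetate (1.2 equiv), K2CO3, acetone, reflux
Reagents that add atoms: methyl bromoacetate, COC(=O)CBr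
Why: Williamson etherification of the last phenol with an activated primary bromo ester is fast and lays down the future bridging oxygen between C1 of ring A and C1 of ring B as an ordinary alkyl aryl ether.

Step 4
Reactants: 7 methyl 2-[3-(benzyloxy)-5-(methoxymethoxy)phenoxy]acetate; 8 methyl acetoacetate
Product: 10 methyl 6-[3-(benzyloxy)-5-(methoxymethoxy)phenoxy]-3,5-dioxohexanoate, via methyl acetoacetate sodium lithium dianion 9 (not isolated)
Conditions: 8 (2.5 equiv), NaH, THF, 0 °C; n-BuLi, 0 °C; then 7, -78 to 0 °C; AcOH quench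
Reagents that add atoms: methyl acetoacetate, COC(=O)CC(C)=O
Why: Claisen-type C-acylation of the terminal carbanion of the acetoacetate dianion by the inductively activated aryloxyacetate should give the 3,5-dioxohexanoate, the excess dianion taking up the acidic proton of the product.

Step 5
Reactants: 10 methyl 6-[3-(benzyloxy)-5-(methoxymethoxy)phenoxy]-3,5-dioxohexanoate
Product: 11 6-{[3-(benzyloxy)-5-(methoxymethoxy)phenoxy]methyl}-4-hydroxy-2H-pyran-2-one
Conditions: DBU (1.5 equiv), toluene, 80 °C; cold aqueous citric acid work-up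
Reagents that add atoms: none
Why: Base-mediated lactonization (intramolecular transesterification of the C5 enol oxygen onto the methyl ester) is the standard closure of 3,5-dioxo esters to 4-hydroxy-2-pyranones and is driven by formation of the conjugated vinylogous acid as its amidinium salt.

Step 6
Reactants: 11 6-{[3-(benzyloxy)-5-(methoxymethoxy)phenoxy]methyl}-4-hydroxy-2H-pyran-2-one; 12 benzyl alcohol
Product: 13 4-(benzyloxy)-6-{[3-(benzyloxy)-5-(methoxymethoxy)phenoxy]methyl}-2H-pyran-2-one
Conditions: BnOH (1.2 equiv), PPh3, DIAD, THF, 0 °C to rt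
Reagents that add atoms: benzyl alcohol, OCc1ccccc1
Why: Mitsunobu alkylation of the acidic 4-hydroxyl (a vinylogous carboxylic acid) should take place on the 4-oxygen and so avoid the C3-benzylation that competes under basic alkylation.

Step 7
Reactants: 13 4-(benzyloxy)-6-{[3-(benzyloxy)-5-(methoxymethoxy)phenoxy]methyl}-2H-pyran-2-one
Product: 15 5-(benzyloxy)-2-[3-(benzyloxy)-5-(methoxymethoxy)phenoxy]benzene-1,3-diol, via ring-opened benzyl keto enoate 14 (not isolated)
Conditions: NaOBn (1.0 M in BnOH, 3 equiv), THF, 0 °C then 65 °C, argon; AcOH quench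
Reagents that add atoms: none
Why: Benzyloxide adds to the lactone carbonyl (pyranone C2) and expels the enolate oxygen on pyranone C6, giving after proton transfer the benzyl (2E)-3-(benzyloxy)-5-oxo-6-aryloxyhex-2-enoate 14, in which the ester and the ketone arm stay cis on the enol-ether double bond as the ring left them. The chain C4 methylene, flanked by the enol-ether carbon and the ketone, is probably the more acidic site, but its enolate can only re-close to the pyranone through oxygen, whereas the less populated enolate at the aryloxy-bearing chain C6 attacks the ester carbonyl in a Claisen (Dieckmann-type) condensation that forms the bond between C1 and C2 of ring B and closes six-membered ring B in a 6-(enolendo)-exo-trig mode. Loss of benzyloxide and two enolizations then give the aromatic resorcinol as its sodium salt, which makes the sequence irreversible and drains the pyranone/open-ester equilibrium. The closest known reaction type is the alkoxide-induced opening of 4-alkoxy-6-alkyl-2-pyranones to 3-alkoxy-5-oxohex-2-enoates followed by intramolecular Claisen condensation to phloroglucinol derivatives. No stereocenter is formed. The step needs carbon acylation to win over oxygen acylation and the enol ether at the future C4 of ring B to stay benzyl: the first is secured by the aryloxy group, which acidifies the attacking methylene, and by aromatization, the second by using benzyloxide as the only alkoxide, so that any addition-elimination exchange at the enol-ether carbon is degenerate.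

Step 8
Reactants: 15 5-(benzyloxy)-2-[3-(benzyloxy)-5-(methoxymethoxy)phenoxy]benzene-1,3-diol
Product: 16 5-(benzyloxy)-2-[3-(benzyloxy)-5-hydroxyphenoxy]benzene-1,3-diol
Conditions: HCl (0.5 M in MeOH), 40 °C
Reagents that add atoms: none
Why: Acid-catalyzed acetal exchange (methanolysis) removes the methoxymethyl ether, methanol trapping the oxocarbenium ion as dimethoxymethane before it can alkylate the electron-rich rings, while the benzyl ethers are untouched.

Step 9
Reactants: 16 5-(benzyloxy)-2-[3-(benzyloxy)-5-hydroxyphenoxy]benzene-1,3-diol; 17 acetic anhydride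
Product: 18 2-[3-(acetyloxy)-5-(benzyloxy)phenoxy]-5-(benzyloxy)-1,3-phenylene diacetate
Conditions: Ac2O (5 equiv), pyridine, DMAP (cat.), CH2Cl2, 0 °C to rt
Reagents that add atoms: acetic anhydride, CC(=O)OC(C)=O
Why: Nucleophile-catalyzed acylation (DMAP) should esterify all three phenols, including the two that flank the diaryl ether, giving groups that survive hydrogenolysis and sulfation.

Step 10
Reactants: 18 2-[3-(acetyloxy)-5-(benzyloxy)phenoxy]-5-(benzyloxy)-1,3-phenylene diacetate
Product: 19 2-[3-(acetyloxy)-5-hydroxyphenoxy]-5-hydroxy-1,3-phenylene diacetate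
Conditions: H2 (1 atm), 10% Pd/C, EtOAc, rt
Reagents that add atoms: none
Why: Catalytic hydrogenolysis of the two aryl benzyl ethers under neutral aprotic conditions should free only the hydroxyls on C5 of ring A and C4 of ring B, the aryl acetates and the diaryl ether being inert.

Step 11
Reactants: 19 2-[3-(acetyloxy)-5-hydroxyphenoxy]-5-hydroxy-1,3-phenylene diacetate; 20 sulfur trioxide-pyridine complex
Product: 21 bis(pyridinium) 3-(acetyloxy)-5-[2,6-bis(acetyloxy)-4-(sulfonatooxy)phenoxy]phenyl sulfate
Conditions: SO3·pyridine (6 equiv), DMF, rt; concentrate, triturate with Et2O, use at once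
Reagents that add atoms: sulfur trioxide-pyridine complex, [O-]S(=O)(=O)[n+]1ccccc1
Why: O-sulfonation of phenols with the SO3·pyridine complex should convert both free phenols into aryl sulfate monoesters, held as pyridinium salts, while the acetates block the other three oxygens.

Step 12
Reactants: 21 bis(pyridinium) 3-(acetyloxy)-5-[2,6-bis(acetyloxy)-4-(sulfonatooxy)phenoxy]phenyl sulfate
Product: 22 3-[2,6-dihydroxy-4-(sulfooxy)phenoxy]-5-hydroxyphenyl hydrogen sulfate (target)
Conditions: NH3 (7 M in MeOH), 0 °C; reverse-phase C18 (H2O/MeOH); strong-acid cation-exchange resin (H+ form), H2O, 0 °C; lyophilize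
Reagents that add atoms: none
Why: Aminolysis of aryl acetates is fast at low temperature and leaves sulfate monoester anions untouched, and a brief cold exchange on a sulfonic acid resin should then give the free hydrogen sulfates before acid-catalyzed desulfation sets in.

**Compound list**
1 | phloroglucinol | Oc1cc(O)cc(O)c1 | starting material
2 | benzyl bromide | BrCc1ccccc1 | starting material
3 | 5-(benzyloxy)benzene-1,3-diol | Oc1cc(O)cc(OCc2ccccc2)c1 | intermediate
4 | chloromethyl methyl ether | COCCl | starting material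
5 | 3-(benzyloxy)-5-(methoxymethoxy)phenol | Oc1cc(OCOC)cc(OCc2ccccc2)c1 | intermediate
6 | methyl bromoacetate | COC(=O)CBr | starting material
7 | methyl 2-[3-(benzyloxy)-5-(methoxymethoxy)phenoxy]acetate | COC(=O)COc1cc(OCOC)cc(OCc2ccccc2)c1 | intermediate
8 | methyl acetoacetate | COC(=O)CC(C)=O | starting material
9 | methyl acetoacetate sodium lithium dianion (not isolated) | [Na+].[Li+].C=C([O-])C=C([O-])OC | intermediate
10 | methyl 6-[3-(benzyloxy)-5-(methoxymethoxy)phenoxy]-3,5-dioxohexanoate | COC(=O)CC(=O)CC(=O)COc1cc(OCOC)cc(OCc2ccccc2)c1 | intermediate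
11 | 6-{[3-(benzyloxy)-5-(methoxymethoxy)phenoxy]methyl}-4-hydroxy-2H-pyran-2-one | O=c1cc(O)cc(COc2cc(OCOC)cc(OCc3ccccc3)c2)o1 | intermediate
12 | benzyl alcohol | OCc1ccccc1 | starting material
13 | 4-(benzyloxy)-6-{[3-(benzyloxy)-5-(methoxymethoxy)phenoxy]methyl}-2H-pyran-2-one | O=c1cc(OCc2ccccc2)cc(COc2cc(OCOC)cc(OCc3ccccc3)c2)o1 | intermediate
14 | benzyl (2E)-3-(benzyloxy)-6-[3-(benzyloxy)-5-(methoxymethoxy)phenoxy]-5-oxohex-2-enoate (not isolated) | O=C(OCc1ccccc1)/C=C(\CC(=O)COc1cc(OCOC)cc(OCc2ccccc2)c1)OCc1ccccc1 | intermediate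
15 | 5-(benzyloxy)-2-[3-(benzyloxy)-5-(methoxymethoxy)phenoxy]benzene-1,3-diol | Oc1cc(OCc2ccccc2)cc(O)c1Oc1cc(OCOC)cc(OCc2ccccc2)c1 | intermediate
16 | 5-(benzyloxy)-2-[3-(benzyloxy)-5-hydroxyphenoxy]benzene-1,3-diol | Oc1cc(OCc2ccccc2)cc(O)c1Oc1cc(O)cc(OCc2ccccc2)c1 | intermediate
17 | acetic anhydride | CC(=O)OC(C)=O | starting material
18 | 2-[3-(acetyloxy)-5-(benzyloxy)phenoxy]-5-(benzyloxy)-1,3-phenylene diacetate | CC(=O)Oc1cc(OCc2ccccc2)cc(OC(C)=O)c1Oc1cc(OC(C)=O)cc(OCc2ccccc2)c1 | intermediate
19 | 2-[3-(acetyloxy)-5-hydroxyphenoxy]-5-hydroxy-1,3-phenylene diacetate | CC(=O)Oc1cc(O)cc(OC(C)=O)c1Oc1cc(O)cc(OC(C)=O)c1 | intermediate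
20 | sulfur trioxide-pyridine complex | [O-]S(=O)(=O)[n+]1ccccc1 | starting material
21 | bis(pyridinium) 3-(acetyloxy)-5-[2,6-bis(acetyloxy)-4-(sulfonatooxy)phenoxy]phenyl sulfate | CC(=O)Oc1cc(OS(=O)(=O)[O-])cc(OC(C)=O)c1Oc1cc(OS(=O)(=O)[O-])cc(OC(C)=O)c1.c1cc[nH+]cc1.c1cc[nH+]cc1 | intermediate
22 | 3-[2,6-dihydroxy-4-(sulfooxy)phenoxy]-5-hydroxyphenyl hydrogen sulfate | O=S(=O)(O)Oc1cc(O)cc(Oc2c(O)cc(OS(=O)(=O)O)cc2O)c1 | target

Total step count: 12
Longest linear sequence: 12 steps (from phloroglucinol 1 to 22)

**Steps most likely to fail**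

Step 7. The open enoate may return to the pyranone through oxygen faster than the minor carbon enolate closes the ring, so that no net conversion occurs, or the alkoxide may cleave the aryloxymethyl ether. The fallback builds the diaryl ether directly by Ullmann coupling. It sets out from 3 and 5. Both phenols of 3 are capped (MOMCl, iPr2NEt, CH2Cl2) to give 5-(benzyloxy)-1,3-bis(methoxymethoxy)benzene F1. Directed ortho-lithiation between the two acetal oxygens (n-BuLi, THF, 0 °C) and an I2 quench give 5-(benzyloxy)-2-iodo-1,3-bis(methoxymethoxy)benzene F2. Copper-catalyzed coupling of F2 with phenol 5 (CuI, picolinic acid, K3PO4, DMSO, 90 °C) gives 5-(benzyloxy)-2-[3-(benzyloxy)-5-(methoxymethoxy)phenoxy]-1,3-bis(methoxymethoxy)benzene F3. The acid methanolysis of step 8 then removes all three acetals, and the route is rejoined at 16.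

Step 4. Proton transfer from the acidic methylene of ester 7 to the dianion (enolization), or quenching of the dianion by the acidic product, may outrun acylation. The fallback uses a stronger acyl donor and a dioxinone as the acetoacetate equivalent. It sets out from 7. Saponification (LiOH, THF/H2O) gives [3-(benzyloxy)-5-(methoxymethoxy)phenoxy]acetic acid F4. 1,1'-Carbonyldiimidazole (THF, rt) gives 2-[3-(benzyloxy)-5-(methoxymethoxy)phenoxy]-1-(1H-imidazol-1-yl)ethan-1-one F5. F5 is added to the lithium dienolate of 2,2,6-trimethyl-4H-1,3-dioxin-4-one (LiN(SiMe3)2, THF, -78 °C) to give 6-{3-[3-(benzyloxy)-5-(methoxymethoxy)phenoxy]-2-oxopropyl}-2,2-dimethyl-4H-1,3-dioxin-4-one F6. Heating F6 in toluene (110 °C) expels acetone; the acylketene is trapped by the enol oxygen and gives 11 directly, so steps 4 and 5 are bypassed and the route is rejoined at 11.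

Step 11. The second sulfation may stall, or the polar pyridinium salt may lose sulfate by solvolysis during isolation. The fallback installs the sulfates as neutral, chromatographable diesters. It sets out from 19. 2,2,2-Trichloroethyl chlorosulfate (Et3N, DMAP, THF, 0 °C to rt) gives 2-[3-(acetyloxy)-5-{[(2,2,2-trichloroethoxy)sulfonyl]oxy}phenoxy]-5-{[(2,2,2-trichloroethoxy)sulfonyl]oxy}-1,3-phenylene diacetate F7, which can be purified on silica. Reductive removal of the trichloroethyl groups (Zn, HCO2NH4, MeOH, rt) gives bis(ammonium) 3-(acetyloxy)-5-[2,6-bis(acetyloxy)-4-(sulfonatooxy)phenoxy]phenyl sulfate F8; any acetate lost here does no harm. The conditions of step 12 (NH3 in MeOH, then cold H+ resin) take F8 to 22, where the route is rejoined.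

**Further compounds**
F1 | step 7 | 5-(benzyloxy)-1,3-bis(methoxymethoxy)benzene | COCOc1cc(OCOC)cc(OCc2ccccc2)c1
F2 | step 7 | 5-(benzyloxy)-2-iodo-1,3-bis(methoxymethoxy)benzene | COCOc1cc(OCc2ccccc2)cc(OCOC)c1I
F3 | step 7 | 5-(benzyloxy)-2-[3-(benzyloxy)-5-(methoxymethoxy)phenoxy]-1,3-bis(methoxymethoxy)benzene | COCOc1cc(OCc2ccccc2)cc(OCOC)c1Oc1cc(OCOC)cc(OCc2ccccc2)c1
F4 | step 4 | [3-(benzyloxy)-5-(methoxymethoxy)phenoxy]acetic acid | OC(=O)COc1cc(OCOC)cc(OCc2ccccc2)c1
F5 | step 4 | 2-[3-(benzyloxy)-5-(methoxymethoxy)phenoxy]-1-(1H-imidazol-1-yl)ethan-1-one | O=C(COc1cc(OCOC)cc(OCc2ccccc2)c1)n1ccnc1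
F6 | step 4 | 6-{3-[3-(benzyloxy)-5-(methoxymethoxy)phenoxy]-2-oxopropyl}-2,2-dimethyl-4H-1,3-dioxin-4-one | CC1(C)OC(=O)C=C(CC(=O)COc2cc(OCOC)cc(OCc3ccccc3)c2)O1
F7 | step 11 | 2-[3-(acetyloxy)-5-{[(2,2,2-trichloroethoxy)sulfonyl]oxy}phenoxy]-5-{[(2,2,2-trichloroethoxy)sulfonyl]oxy}-1,3-phenylene diacetate | CC(=O)Oc1cc(OS(=O)(=O)OCC(Cl)(Cl)Cl)cc(OC(C)=O)c1Oc1cc(OS(=O)(=O)OCC(Cl)(Cl)Cl)cc(OC(C)=O)c1
F8 | step 11 | bis(ammonium) 3-(acetyloxy)-5-[2,6-bis(acetyloxy)-4-(sulfonatooxy)phenoxy]phenyl sulfate | CC(=O)Oc1cc(OS(=O)(=O)[O-])cc(OC(C)=O)c1Oc1cc(OS(=O)(=O)[O-])cc(OC(C)=O)c1.[NH4+].[NH4+]
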